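The readings are simulated from invented constants; scatter was added.

**One step.** In a one-step world, reagent fed into the flask is either free or has become target, and the loss of starting material equals the gain of target. Here you follow the flasks green, red and blue, fed steadily over the dosing time. Reagent is the limiting reagent by charge, even in blue, where its charge is less than that of starting material.

| setting | epsilon | gamma | green | blue | red |
|---|---|---|---|---|---|
| starting material | 0.25 M | 0.25 M | 0.25 M | 0.25 M | 0.25 M |
| reagent | 0.15 M (fed, over 15 min) | 0.17 M (fed, over 15 min) | 0.120 M (fed, over 15 min) | 0.210 M (fed, over 15 min) | 0.160 M (fed, over 15 min) |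
| remark | run made earlier | run made earlier |  |  |  |
| time |  |  | 15 min | 15 min | 15 min |

| run | time / min | starting material / % | target / % |
|---|---|---|---|
| epsilon | 0.833 | 100.5 | 0.1 |
| epsilon | 1.50 | 99.3 | 0.7 |
| epsilon | 3.00 | 99.0 | 0.4 |
| epsilon | 6.00 | 94.2 | 0.1 |
| epsilon | 10.0 | 86.6 | 2.5 |
| gamma | 0.833 | 100.7 | 0 |
| gamma | 1.50 | 98.6 | 0.5 |
| gamma | 3.00 | 97.4 | 0.4 |
| gamma | 6.00 | 93.2 | 0.5 |
| gamma | 10.0 | 84.6 | 2.6 |

(standard deviation of a reading: 0.5 percentage points)

1. part of the starting material that has reacted at the end, green
2. part of the starting material that has reacted at the end, blue
3. part of the starting material that has reacted at the end, red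
4. what raising the concentration of reagent from its lowest to its highest value here does to the part of the starting material that has reacted (changes below 5 percentage points count as none) (it rises / no change / it falls)

- what has gone from starting material into another species counts as reacted, even if it can come back

**The ledger.** Take epsilon at 10.0 min and assume one reagent per starting material. So far 0.100 M of reagent has been fed. The lost starting material amounts to 0.0335 M, so that much reagent is bound. Target holds 0.00625 M of it, which leaves 0.0273 M in a form not read, presumably an intermediate. The remaining 0.0665 M is free, and the books close. The free share of the fed reagent reads 66.5 % in epsilon and 66.0 % in gamma, so the two flasks read alike.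

**The freeze.** I therefore freeze that share, which makes free reagent a steady part of what has been fed. The logarithm of c(starting material) then falls in proportion to the exposure: the charge times the time squared, divided by 2 and by the dosing time. Epsilon gives 0.288 M⁻¹ min⁻¹ per unit of exposure and gamma 0.295 M⁻¹ min⁻¹. Their mean, 0.291 M⁻¹ min⁻¹, is the exposure constant, a reading with the scatter of its readings.

**My reckoning.** At 15 min this gives 23.1 % for green, 29.5 % for red and 36.8 % for blue. That is a rise of 14 percentage points, more than the margin of 5 points. At 6.00 min epsilon's quotient read 0.332 M⁻¹ min⁻¹, higher than the exposure constant, which hints that my figures may run high.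

**The result.** The forecast gave 21 % for green, 27 % for red and 34 % for blue, in each flask lower than my figure, and for the trend it rises, in its words “so conversion rises with reagent”. The flasks give 19.1 % for green, 24.6 % for red and 30.9 % for blue; raising the reagent from lowest to highest, it rises, by 12 points.

    starting material + reagent ⇌ intermediate (K = 4.20 M⁻¹, k = 0.00830 M⁻¹ s⁻¹)
    intermediate ⇌ target + by-product (K = 0.140 M, k = 0.00100 s⁻¹)
    starting material + by-product ⇌ idle adduct, settled at all times (K = 1.80 M⁻¹)

**Still moving.** Blue's end state gives a quotient of 0.234 M⁻¹ min⁻¹, lower than the exposure constant. Blue has not come to rest at 15.0 min. By 150 min the part reacted would reach 55.0 %, target would go from 8.45 % to 33.1 %, and free reagent from 65.6 % to 41.1 % of its charge.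

**Second flask.** Take blue's reagent charge with 0.10 M of starting material. The exposure contains no c(starting material), so the exposure constant gives 36.8 %. The flask gives 35.2 %, with 84 % of its reagent free at the end.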